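The data are simulated with constants of no real substance; scatter was added.

The constants come first, and I read them from the fraction left, not the fraction made.

in all of them: gas 55 mM (held)

| charge | substrate | temperature | remark | time |
|---|---|---|---|---|
| delta | 1.1 M | −5 °C | run made earlier |  |
| beta | 1.8 M | 28 °C | run made earlier |  |
| south-east | 0.80 M | 10 °C |  | 30 h |
| west | 0.80 M | −20 °C |  | 30 h |
| east | 0.80 M | 40 °C |  | 30 h |
| south | 0.80 M |  | at 40 °C until 20 h, from then on at −20 °C | 30 h |

| run | time / h | target / % |
|---|---|---|
| delta | 8.00 | 25 |
| delta | 15.0 | 37 |
| delta | 25.0 | 53 |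
| delta | 30.0 | 58 |
| delta | 40.0 | 70 |
| delta | 48.0 | 77 |
| delta | 60.0 | 83 |
| beta | 1.50 | 3 |
| beta | 3.00 | 11 |
| beta | 5.00 | 14 |
| beta | 6.00 | 19 |
| beta | 8.00 | 28 |
| beta | 10.0 | 30 |
| beta | 12.0 | 38 |

(scatter of a reading: 2 percentage points)

- at the start none of the gas is in solution

1. the best flask by amount of target, in percent of the substrate charged; "all alike" if 1.5 percentage points covers them all (south-east / west / east / south / all alike)
2. amount of target at the end, in percent of the substrate charged, south-east
3. amount of target at the end, in percent of the substrate charged, west
4. amount of target at the end, in percent of the substrate charged, east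
5. amount of target at the end, in percent of the substrate charged, south

If every reacted part of the delta run is target, its last reading of 83% at 60.0 h gives 0.0295 h⁻¹. I call this the loss constant, minus the logarithm of the fraction left, divided by the time.

Does it stay constant as the substrate falls? The delta reading at 30.0 h gives 0.0289 h⁻¹, so with the gas held I treat the loss as pseudo-first-order, and the charge drops out of the percentages.

Does temperature move it? The last beta reading gives 0.0398 h⁻¹, a ratio of 1.35 to delta, so between these two runs it reads as moving weakly.

What does that leave at 30 h? The delta constant leaves 41.2% and the beta constant 30.3%, and south-east should fall between them. East, warmer than south-east and west, should lose the most substrate. South shares east's first 20 h and then goes cold, so I place it behind east. West is colder than delta, and the constant reads lower in delta than in beta, so my estimate for west lies below 58.8% of target.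

The forecast, holding that “so concentration should not matter”, names east with 64%, 54%, 72% and 67% for south-east, west, east and south.

The flasks give 66.2%, 44.9%, 73.4% and 66.7% in that order, with east ahead.

    coupling partner ⇌ dormant form (K = 39.0, k = 0.0580 h⁻¹, Ea = 88.0 kJ mol⁻¹, ΔH = −17.0 kJ mol⁻¹)
    substrate ⇌ tight pair (K = 0.00170, k = 0.140 h⁻¹, Ea = 73.0 kJ mol⁻¹, ΔH = −44.0 kJ mol⁻¹)
    gas ⇌ coupling partner, rate k3*(csat - [coupling partner]) (kL = 21.0 h⁻¹)
    coupling partner + loose pair → isomer of the product (k = 370 L mol⁻¹ h⁻¹, Ea = 54.0 kJ mol⁻¹)
    tight pair ⇌ loose pair (K = 0.410, k = 99.0 h⁻¹, Ea = 77.0 kJ mol⁻¹, ΔH = −63.0 kJ mol⁻¹)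
    coupling partner + tight pair → target (k = 340 L mol⁻¹ h⁻¹, Ea = 48.0 kJ mol⁻¹)
    (constants at −20 °C)

The delta constant gives west 41.2% left and west holds 37% of substrate, yet beside 44.9% of target west holds 18.5% of isomer of the product at 30.0 h, so target is a share of 70.8% of these two. At 10.7 h in west, the half-life of tight pair by the forward passing into loose pair alone is 0.42 min, shorter than the 2.3 min by coupling with coupling partner into target.

For west left until 5.0 d, the constant gives 2.90% left, and that share gives 68.7% of target. The computed flask holds 1.75% of substrate and 69.6% of target.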